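Labdane numbering is used for every compound: C1–C10 form the decalin, C11–C16 the side chain, C17 sits on C8, C18 (CH2O) and C19 (CH3) on C4, C20 on C10.

## The problem

Compound 34 is an ent-labdane: a trans-fused decalin (rings A and B) with a 3-methylidenepent-4-enyl chain on C9 and six stereocentres, (4S,5S,6R,8S,9S,10R). C4 and C10 are quaternary carbons and C8 is a tertiary carbinol. The methyl groups C19, C20 and C17 are axial on one face; the C18 hydroxymethyl group, the 6-acetate, the 8-hydroxyl and the C9 chain are equatorial. C4 carries two groups of nearly equal size (CH3 and CH2O), so it cannot direct a neighbouring centre and must itself be set from C5. C10, once in place with its axial methyl, shields one face of ring B and can then control C8 (oxygen from the opposite face), C6 (equatorial alcohol as the thermodynamic product) and, through a C6 ketone, the trans ring fusion at C5. The 2-substituted 1,3-diene will not survive dissolving metals, electrophilic oxidants or strong acid; the tertiary alcohol is prone to elimination or retro-aldol cleavage once C6 is a ketone; and the secondary acetate can only be placed beside the primary C18 alcohol while the latter is masked. The feature that invites the key step is the quaternary C10 flanked by C9 and C1: a carbene at C9, tied to C5 through C8, C7 and C6, can add across a C10=C1 double bond of ring A, closing ring B through C9–C10 and a cyclopropane through C9–C1. The extra C9–C1 bond is exocyclic to the C8 ketone ring and aligned with its π system, so Li/NH3 should cut it, leaving C1 as a methylene and a regiodefined C8/C9 enolate for C11. The cost is that the tether delivers C9 only to its own face of ring A, giving a cis ring fusion that must later be inverted at C5.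

## Retrosynthesis

**Diene, acetate and C18 silyl group (34 to 31).** The C13=C16 and C14=C15 bonds are cut back to the terminal alkyne of 31, after removing the silyl group (33) and the acetate (32). Enyne cross-metathesis with ethylene gives only the 2-substituted diene, whereas dehydration of a 13-ol would give isomer mixtures. The forward reaction must tolerate a free tertiary alcohol and an acetate, and it comes last because nothing earlier in ring B is compatible with a diene.

**Alkyne carbon C14 (31 to 27).** The C13≡C14 bond is cut (Ohira–Bestmann) to lactol 30, which comes from triol 29 and so from the allyl group of diol 27. Allyl bromide is the most reliable three-carbon electrophile for a hindered enolate, and the allyl group is inert to every ring-B operation. A butynyl or dienyl halide would alkylate poorly and would not survive Li/NH3.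

**The two C–O bonds of ring B (27 to 24).** C6–OH and C8–OH are traced to epoxy ketone 25 and enone 24. The more familiar sequence (8(17)-alkene, epoxidation, hydride opening) was set aside: a 6-ketone is needed to invert C5, and under base it would draw an 8(17)-alkene into conjugation or eliminate an 8-hydroxyl. The plan uses that conjugation instead. The forward steps need oxygen delivered to C8 anti to C20 and an equatorial 6-alcohol.

**C17 and the ring fusion (24 to 20).** The C8=C17 bond is cut to ketone 20 via 21, 22 and 23. Enone 24 is the conjugated, trans-fused isomer of 23, so C5 inversion and alkene migration are one equilibration. Ketone 20 is simpler by one carbon and still has the cis fusion left by the key step.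

**C9–C11 and the temporary bond (20 to 18).** Cutting C9–C11 and re-forming C1–C9 gives cyclopropyl ketone 18. No other precursor offers a C9 enolate free of competition from C7. The forward step needs cleavage of the exocyclic cyclopropane bond and alkylation on the convex face of the cis-decalin.

**Key disconnection (18 to 17).** C9–C10 and C9–C1 are cut to diazoketone 17, a monocyclic ring-A cyclohexene. A conjugate addition to build quaternary C10 would be much harder. The forward step needs face selectivity, supplied by C5 with C6 cis to C18.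

**Chain end (17 to 12).** C9 comes from diazomethane via acid 15, alcohol 13 and PMB ether 12. These are functional-group changes only, with two silyl ethers chosen to survive Li/NH3 and to be removable one at a time.

**C4 quaternary centre (12 to 8).** The C4–C19 bond is cut: 12 comes from alcohol 11 and ester 10, and 10 from ester 8 by enolate methylation. Building C4 before C5 was rejected because CH3 and CH2OR give an adjacent enolate no usable facial bias. Made after C5, C4 is set by a large vicinal group, and methylation anti to the C5 chain puts C18 cis to C6 as the key step requires.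

**C20 (8 to 5).** The C10–C20 bond is cut to vinyl triflate 7 and ketone 5. Kinetic enolisation toward C1 fixes the alkene position, which dehydration or deconjugation could not do reliably.

**C5–C6 and the first stereocentre (5 to 1 and 2).** The C5–C6 bond is cut to enol silane 3 and aldehyde 2; 3 comes from enone ester 1 by asymmetric conjugate reduction. Both starting materials are simple and achiral. The forward step needs hydride added β to the ketone and an aldol anti to the C4 ester.

## Roads not taken

**Alternative 1:** The C18–O bond is made last on a C4 gem-dimethyl decalin. The 6-O-diethylsilyl ether A1 would undergo dehydrogenative C–H silylation ([Rh(cod)Cl]2, Xantphos, norbornene) at the equatorial C4 methyl to give oxasilinane A2, and oxidation of the C–Si bond would unveil the C18 oxygen.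
- Merits: ring A needs no C4 stereocentre, and the gem-dimethyl decalin is the pattern of abundant chiral-pool labdanes. In step count this road is clearly better than the chosen plan.
- Weak points: the 6-oxygen is gauche to both the equatorial and the axial methyl, so the choice between them is not assured. The side chain and 8-hydroxyl must be masked as in A1. After oxidation the 6-position must be acetylated beside a free primary alcohol, costing a protection cycle. The decisive C–H step falls late on precious material.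
- What the chosen plan sets against it: C18 carries its oxygen from the first step with unambiguous configuration.

**Alternative 2:** C5–C10 and C8–C9 are cut together. Furan–enal A3 would cyclise under Me2AlCl to the oxygen-bridged adduct A4.
- Merits: both rings and both bonds form in one step, the C8–O bond and C17 arrive already in place, and the aldehyde is a handle for the side chain. It is more convergent than the chosen plan.
- Weak points: the cycloaddition is reversible and must form a quaternary C10 and a fully substituted bridgehead C5 from a β,β-disubstituted enal. The only element biasing the face is the CH3/CH2O difference at C4, which is slight. The bridge must then be opened at C5–O with hydrogen delivered for a trans fusion, and C6 must be oxygenated regioselectively.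
- What the chosen plan sets against it: ring closure is irreversible, and C10 is tied to C5 by a tether, not by a weak steric bias.

**Alternative 3:** C1–C10 and C4–C5 are cut. Quinone A5 and diene A6 would combine under a chiral oxazaborolidinium catalyst (oxazaborolidine protonated by HNTf2) to give the cis-fused ene-dione A7.
- Merits: one catalytic step delivers the whole decalin with C4 and C10 set, the C7=C8 enone with its methyl, and oxygen at C6. It reaches the stage of enone 24 far sooner than the chosen plan.
- Weak points: the diene terminus is 1,1-disubstituted and must bond next to a methyl-bearing dienophile carbon, which is a slow and crowded cycloaddition. The C9 carbonyl, neopentyl to C10, must then be exchanged for a hydrogen and the C11 chain with control of C9. The ring-A alkene must be reduced selectively and C5 inverted.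
- What the chosen plan sets against it: the regiodefined C9 enolate that falls out of the cyclopropane cleavage.

Key step: step 11

Remark: the copper hydride bearing (R)-DTBM-SEGPHOS is assumed to deliver hydride with the facial sense known for 3-alkylcyclohexenones, giving (4R)-3; if the sense is opposite, the (S)-ligand is used.
Remark: the aldol is assumed to give mainly the (6S)-carbinol drawn; the C6 epimer behaves alike and both converge at ketone 23.
Remark: 1 and 2 are taken as catalogue chemicals.

## Route

Step 1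
Reactants: 1 methyl 3-oxocyclohex-1-ene-1-carboxylate; 2 3-[(4-methoxybenzyl)oxy]propanal
Product: 4 methyl (1R,2R)-2-[(1S)-1-hydroxy-3-[(4-methoxybenzyl)oxy]propyl]-3-oxocyclohexane-1-carboxylate, via enol silane 3 (not isolated)
Conditions: Cu(OAc)2·H2O (3 mol %), (R)-DTBM-SEGPHOS (3 mol %), (EtO)2MeSiH, toluene, 0 °C; then 2, TiCl4, CH2Cl2, –78 °C
Reagents that add atoms: none
Why: Copper hydride-catalysed asymmetric 1,4-hydrosilylation adds hydride β to the ketone (at C4) under ligand control and gives the regiodefined enol silane 3; the Mukaiyama aldol with 2 then forms C5–C6 anti to the C4 ester (2,3-trans), so C5 is fixed in absolute terms by C4. C6 arises from the open transition state and its configuration is immaterial because C6 later becomes a ketone.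

Step 2
Reactants: 4 methyl (1R,2R)-2-[(1S)-1-hydroxy-3-[(4-methoxybenzyl)oxy]propyl]-3-oxocyclohexane-1-carboxylate
Product: 5 methyl (1R,2R)-2-[(1S)-3-[(4-methoxybenzyl)oxy]-1-(triethylsilyloxy)propyl]-3-oxocyclohexane-1-carboxylate
Conditions: Et3SiOTf, 2,6-lutidine, CH2Cl2, –78 °C
Reagents that add atoms: triethylsilyl trifluoromethanesulfonate, CC[Si](CC)(CC)OS(=O)(=O)C(F)(F)F
Why: Silylation of the β-hydroxy ketone under non-nucleophilic base stops retro-aldol and dehydration. The triethylsilyl group is bulky enough to hinder attack of the C6 oxygen on the later carbenoid, yet labile enough to be removed beside a triisopropylsilyl ether.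

Step 3
Reactants: 5 methyl (1R,2R)-2-[(1S)-3-[(4-methoxybenzyl)oxy]-1-(triethylsilyloxy)propyl]-3-oxocyclohexane-1-carboxylate
Product: 7 methyl (1R,2R)-2-[(1S)-3-[(4-methoxybenzyl)oxy]-1-(triethylsilyloxy)propyl]-3-(trifluoromethylsulfonyloxy)cyclohex-3-ene-1-carboxylate, via potassium enolate 6 (not isolated)
Conditions: KN(SiMe3)2, THF, –78 °C; then PhNTf2, –78 → 0 °C
Reagents that add atoms: N-phenylbis(trifluoromethanesulfonimide), O=S(=O)(N(c1ccccc1)S(=O)(=O)C(F)(F)F)C(F)(F)F
Why: Kinetic deprotonation takes the C1 methylene in preference to the hindered tertiary C5–H and the less acidic ester α-H, and O-triflation of the enolate fixes the double bond at C10=C1. C5 is then no longer epimerisable.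

Step 4
Reactants: 7 methyl (1R,2R)-2-[(1S)-3-[(4-methoxybenzyl)oxy]-1-(triethylsilyloxy)propyl]-3-(trifluoromethylsulfonyloxy)cyclohex-3-ene-1-carboxylate
Product: 8 methyl (1R,2S)-2-[(1S)-3-[(4-methoxybenzyl)oxy]-1-(triethylsilyloxy)propyl]-3-methylcyclohex-3-ene-1-carboxylate
Conditions: MeMgBr, Fe(acac)3 (5 mol %), THF/NMP, –30 °C
Reagents that add atoms: methylmagnesium bromide, C[Mg]Br
Why: Iron-catalysed Kumada-type cross-coupling of an alkenyl triflate with a methyl Grignard reagent is faster at low temperature than addition to the hindered ester, and installs C20 on the trisubstituted alkene.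

Step 5
Reactants: 8 methyl (1R,2S)-2-[(1S)-3-[(4-methoxybenzyl)oxy]-1-(triethylsilyloxy)propyl]-3-methylcyclohex-3-ene-1-carboxylate
Product: 10 methyl (1S,2R)-2-[(1S)-3-[(4-methoxybenzyl)oxy]-1-(triethylsilyloxy)propyl]-1,3-dimethylcyclohex-3-ene-1-carboxylate, via lithium ester enolate 9 (not isolated)
Conditions: LiN(iPr)2, THF, –78 °C; then MeI, DMPU, –78 → –40 °C
Reagents that add atoms: iodomethane, CI
Why: Ester enolate alkylation; A(1,3) strain with the exocyclic enolate turns the large C5 chain pseudoaxial, so MeI enters the opposite face. C19 therefore ends trans to C6 and the ester carbon C18 cis to C6, which is the relationship the key step needs.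

Step 6
Reactants: 10 methyl (1S,2R)-2-[(1S)-3-[(4-methoxybenzyl)oxy]-1-(triethylsilyloxy)propyl]-1,3-dimethylcyclohex-3-ene-1-carboxylate
Product: 11 [(1S,2R)-2-[(1S)-3-[(4-methoxybenzyl)oxy]-1-(triethylsilyloxy)propyl]-1,3-dimethylcyclohex-3-en-1-yl]methanol
Conditions: LiAlH4, Et2O, 0 °C
Reagents that add atoms: none
Why: Hydride reduction of the neopentyl ester to the primary C18 alcohol; silyl and benzyl-type ethers are inert and no stereocentre is touched.

Step 7
Reactants: 11 [(1S,2R)-2-[(1S)-3-[(4-methoxybenzyl)oxy]-1-(triethylsilyloxy)propyl]-1,3-dimethylcyclohex-3-en-1-yl]methanol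
Product: 12 18-O-triisopropylsilyl ether of 11, (4S,5R,6S)
Conditions: iPr3SiOTf, 2,6-lutidine, CH2Cl2, 0 °C
Reagents that add atoms: triisopropylsilyl trifluoromethanesulfonate, CC(C)[Si](OS(=O)(=O)C(F)(F)F)(C(C)C)C(C)C
Why: Silylation with the triflate overcomes the neopentyl hindrance. The triisopropylsilyl ether is chosen because it survives Li/NH3, mild acid and base and leaves only at the end.

Step 8
Reactants: 12 18-O-triisopropylsilyl ether of 11, (4S,5R,6S)
Product: 13 (3S)-3-[(1R,6S)-2,6-dimethyl-6-[(triisopropylsilyloxy)methyl]cyclohex-2-en-1-yl]-3-(triethylsilyloxy)propan-1-ol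
Conditions: DDQ, CH2Cl2/pH 7 buffer, 0 °C
Reagents that add atoms: none
Why: Oxidative cleavage of the 4-methoxybenzyl ether by benzylic hydride abstraction and hydrolysis; the silyl ethers and the trisubstituted alkene are unaffected under buffered conditions.

Step 9
Reactants: 13 (3S)-3-[(1R,6S)-2,6-dimethyl-6-[(triisopropylsilyloxy)methyl]cyclohex-2-en-1-yl]-3-(triethylsilyloxy)propan-1-ol
Product: 15 (3S)-3-[(1R,6S)-2,6-dimethyl-6-[(triisopropylsilyloxy)methyl]cyclohex-2-en-1-yl]-3-(triethylsilyloxy)propanoic acid, via aldehyde 14 (not isolated)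
Conditions: TEMPO (cat.), PhI(OAc)2, MeCN/aqueous pH 7 buffer, rt
Reagents that add atoms: water, O
Why: Oxoammonium oxidation of the primary alcohol to the aldehyde, whose hydrate is oxidised on to the acid; buffering protects the triethylsilyl ether and the alkene is not attacked.

Step 10
Reactants: 15 (3S)-3-[(1R,6S)-2,6-dimethyl-6-[(triisopropylsilyloxy)methyl]cyclohex-2-en-1-yl]-3-(triethylsilyloxy)propanoic acid
Product: 17 (4S)-1-diazo-4-[(1R,6S)-2,6-dimethyl-6-[(triisopropylsilyloxy)methyl]cyclohex-2-en-1-yl]-4-(triethylsilyloxy)butan-2-one, via mixed anhydride 16 (not isolated)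
Conditions: i-BuOCOCl, Et3N, THF, –15 °C; then CH2N2, Et2O, 0 °C
Reagents that add atoms: diazomethane, C=[N+]=[N-]
Why: Acylation of diazomethane by the mixed carbonic anhydride (Arndt–Eistert-type diazoketone synthesis) avoids an acid chloride and HCl, which the silyl ether would not tolerate; C9 is introduced here.

Step 11
Reactants: 17 (4S)-1-diazo-4-[(1R,6S)-2,6-dimethyl-6-[(triisopropylsilyloxy)methyl]cyclohex-2-en-1-yl]-4-(triethylsilyloxy)butan-2-one
Product: 18 (1S,4S,5R,6S,9R,10R)-1,9-cyclo-4,10-dimethyl-6-(triethylsilyloxy)-4-[(triisopropylsilyloxy)methyl]decalin-8-one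
Conditions: Rh2(OAc)4 (1 mol %), CH2Cl2, rt, slow addition of 17
Reagents that add atoms: none
Why: Rh2(OAc)4 decomposes 17 with loss of N2 to an electrophilic divalent-rhodium carbenoid at C9, which adds to the electron-rich trisubstituted C10=C1 alkene in a concerted, asynchronous [2+1] step. The closest known reaction type is the intramolecular cyclopropanation of δ,ε-unsaturated α-diazoketones to bicyclo[4.1.0]heptan-2-ones. Ring B closes through C9–C10 as a six-membered ketone ring, the carbenoid carbon bonding first to the proximal, fully substituted alkene carbon, and the cyclopropane closes through C9–C1. The four-atom tether reaches only the alkene face on which C6 is attached to C5, so C9 is delivered syn to C6 and C18 and the C20 methyl is pushed to the opposite face. C10 is therefore controlled by C5, and C1 and C9 follow from the geometry of the cis-fused tricycle. The step needs this face selectivity and also chemoselectivity for cyclopropanation over 1,5-insertion into the allylic C5–H bond or capture by the C6 oxygen; the nucleophilic alkene, the bulky silyl ether, the carboxylate ligands and slow addition favour the cycloaddition. Full substitution at C10, which would defeat a conjugate addition, is no obstacle to a carbenoid.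

Step 12
Reactants: 18 (1S,4S,5R,6S,9R,10R)-1,9-cyclo-4,10-dimethyl-6-(triethylsilyloxy)-4-[(triisopropylsilyloxy)methyl]decalin-8-one
Product: 20 (4S,5R,6S,9S,10R)-9-allyl-4,10-dimethyl-6-(triethylsilyloxy)-4-[(triisopropylsilyloxy)methyl]decalin-8-one (cis-fused), via lithium enolate 19 (not isolated)
Conditions: Li, NH3(l)/THF, t-BuOH (1 equiv), –78 °C; isoprene; then CH2=CHCH2Br, –78 → –33 °C
Reagents that add atoms: allyl bromide, C=CCBr
Why: The ketyl radical anion cleaves the cyclopropane bond that overlaps best with the carbonyl π system, C1–C9, which is exocyclic to ring B; the C1 carbanion is protonated by t-BuOH, leaving the regiodefined enolate 19 (reductive alkylation of a cyclopropyl ketone). Allyl bromide then attacks C9 on the convex face of the cis-decalin, the face of H5 and C20, so C11 ends syn to C20.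

Step 13
Reactants: 20 (4S,5R,6S,9S,10R)-9-allyl-4,10-dimethyl-6-(triethylsilyloxy)-4-[(triisopropylsilyloxy)methyl]decalin-8-one
Product: 21 (4S,5R,6S,9R,10S)-9-allyl-4,10-dimethyl-8-methylidene-6-(triethylsilyloxy)-4-[(triisopropylsilyloxy)methyl]decalin
Conditions: Zn, CH2Br2, TiCl4, THF/CH2Cl2, 0 °C → rt
Reagents that add atoms: dibromomethane, BrCBr
Why: Takai–Lombardo methylenation uses a non-basic gem-dimetallic reagent, so the hindered ketone gains C17 without epimerisation at C9 or β-elimination of the C6 silyloxy group.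

Step 14
Reactants: 21 (4S,5R,6S,9R,10S)-9-allyl-4,10-dimethyl-8-methylidene-6-(triethylsilyloxy)-4-[(triisopropylsilyloxy)methyl]decalin
Product: 22 (4S,5R,6S,9R,10S)-9-allyl-4,10-dimethyl-8-methylidene-4-[(triisopropylsilyloxy)methyl]decalin-6-ol
Conditions: PPTS, MeOH/CH2Cl2, 0 °C
Reagents that add atoms: none
Why: Acid-catalysed methanolysis removes the triethylsilyl ether, which is far more labile at silicon than the triisopropylsilyl ether; the acid is too weak to move the exocyclic alkene.

Step 15
Reactants: 22 (4S,5R,6S,9R,10S)-9-allyl-4,10-dimethyl-8-methylidene-4-[(triisopropylsilyloxy)methyl]decalin-6-ol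
Product: 23 (4S,5R,9R,10S)-9-allyl-4,10-dimethyl-8-methylidene-4-[(triisopropylsilyloxy)methyl]decalin-6-one (cis-fused)
Conditions: Dess–Martin periodinane, NaHCO3, CH2Cl2, 0 °C → rt
Reagents that add atoms: none
Why: Buffered hypervalent-iodine oxidation of the hindered secondary alcohol gives the β,γ-unsaturated ketone; C6 loses its provisional configuration here.

Step 16
Reactants: 23 (4S,5R,9R,10S)-9-allyl-4,10-dimethyl-8-methylidene-4-[(triisopropylsilyloxy)methyl]decalin-6-one
Product: 24 (4S,5S,9R,10S)-9-allyl-4,8,10-trimethyl-4-[(triisopropylsilyloxy)methyl]-Δ7-octalin-6-one (trans-fused)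
Conditions: NaOMe (cat.), MeOH, 0 °C → rt
Reagents that add atoms: none
Why: Deprotonation at C7 gives a dienolate that is reprotonated at C17, drawing the alkene into conjugation, and reversible enolisation toward C5 equilibrates the ring fusion to the more stable trans-decalin, as with other 7-en-6-ones. The conditions are kept mild so that the γ-hydrogen at C9 is not exchanged.

Step 17
Reactants: 24 (4S,5S,9R,10S)-9-allyl-4,8,10-trimethyl-4-[(triisopropylsilyloxy)methyl]-Δ7-octalin-6-one
Product: 25 (4S,5S,7R,8R,9S,10S)-9-allyl-7,8-epoxy-4,8,10-trimethyl-4-[(triisopropylsilyloxy)methyl]decalin-6-one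
Conditions: 30% H2O2, NaOH, MeOH, 0 °C → rt
Reagents that add atoms: hydrogen peroxide, OO
Why: Weitz–Scheffer nucleophilic epoxidation; hydroperoxide adds to C8 on the face opposite the axial C20 methyl, which sets the C8–O bond with C17 axial. The isolated allyl group is not attacked by a nucleophilic oxidant.

Step 18
Reactants: 25 (4S,5S,7R,8R,9S,10S)-9-allyl-7,8-epoxy-4,8,10-trimethyl-4-[(triisopropylsilyloxy)methyl]decalin-6-one
Product: 27 (4S,5S,6R,8S,9S,10R)-9-allyl-4,8,10-trimethyl-4-[(triisopropylsilyloxy)methyl]decalin-6,8-diol, via hydroxy ketone 26 (not isolated)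
Conditions: Li, NH3(l)/THF, –78 °C; then EtOH, –78 → –33 °C; NH4Cl
Reagents that add atoms: none
Why: Two-electron reduction cleaves the Cα–O bond of the α,β-epoxy ketone and leaves the enolate of 26 with the C8–O bond intact; protonation by ethanol and further dissolving-metal reduction give the thermodynamically preferred equatorial 6-alcohol. An axial alcohol would be syn-diaxial to three methyl groups.

Step 19
Reactants: 27 (4S,5S,6R,8S,9S,10R)-9-allyl-4,8,10-trimethyl-4-[(triisopropylsilyloxy)methyl]decalin-6,8-diol
Product: 29 (4S,5S,6R,8S,9S,10R)-9-(3-hydroxypropyl)-4,8,10-trimethyl-4-[(triisopropylsilyloxy)methyl]decalin-6,8-diol, via alkylborane 28 (not isolated)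
Conditions: 9-BBN (excess), THF, 0 °C → rt; then NaOH, H2O2, 0 °C
Reagents that add atoms: hydrogen peroxide, OO
Why: Anti-Markovnikov hydroboration of the only alkene and oxidation of the C–B bond with retention give the primary C13 alcohol.

Step 20
Reactants: 29 (4S,5S,6R,8S,9S,10R)-9-(3-hydroxypropyl)-4,8,10-trimethyl-4-[(triisopropylsilyloxy)methyl]decalin-6,8-diol
Product: 30 8,13-lactol (13-hydroxy-8,13-epoxide) of the 6-ol, (4S,5S,6R,8S,9S,10R), anomers
Conditions: TEMPO (cat.), PhI(OAc)2 (1.1 equiv), CH2Cl2, rt
Reagents that add atoms: none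
Why: The oxoammonium oxidant takes the primary alcohol in preference to the hindered secondary one; the aldehyde is trapped by the C8 hydroxyl as a six-membered lactol. The limiting amount of oxidant is meant to stop there.

Step 21
Reactants: 30 8,13-lactol of the 6-ol, (4S,5S,6R,8S,9S,10R)
Product: 31 (4S,5S,6R,8S,9S,10R)-9-(but-3-ynyl)-4,8,10-trimethyl-4-[(triisopropylsilyloxy)methyl]decalin-6,8-diol
Conditions: MeC(O)C(N2)P(O)(OMe)2, K2CO3, MeOH, 0 °C → rt
Reagents that add atoms: dimethyl (1-diazo-2-oxopropyl)phosphonate, CC(=O)C(=[N+]=[N-])P(=O)(OC)OC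
Why: Ohira–Bestmann (Seyferth–Gilbert) homologation acts on the open hydroxy aldehyde in equilibrium with the lactol and adds C14 as the alkyne terminus; no acetate is present yet to be cleaved by methanolic carbonate.

Step 22
Reactants: 31 (4S,5S,6R,8S,9S,10R)-9-(but-3-ynyl)-4,8,10-trimethyl-4-[(triisopropylsilyloxy)methyl]decalin-6,8-diol
Product: 32 6-acetate of 31, (4S,5S,6R,8S,9S,10R)
Conditions: Ac2O, DMAP (cat.), pyridine, rt
Reagents that add atoms: acetic anhydride, CC(=O)OC(C)=O
Why: DMAP-catalysed acylation takes the secondary equatorial 6-hydroxyl; the tertiary 8-hydroxyl is inert under these conditions and C18 is masked.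

Step 23
Reactants: 32 6-acetate of 31, (4S,5S,6R,8S,9S,10R)
Product: 33 18-O-triisopropylsilyl ether of 34
Conditions: ethylene (1 atm), second-generation Grubbs catalyst (H2IMes)(PCy3)Cl2Ru=CHPh (5 mol %), CH2Cl2, 40 °C
Reagents that add atoms: ethylene, C=C
Why: Enyne cross-metathesis: the ruthenium methylidene adds to the terminal alkyne, the vinylcarbene is released by ethylene, and the 2-substituted 1,3-diene results with C15 and C16 from ethylene.

Step 24
Reactants: 33 18-O-triisopropylsilyl ether of 34
Product: 34 (4S,5S,6R,8S,9S,10R)-6-acetoxylabda-13(16),14-diene-8,18-diol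
Conditions: HF·pyridine, pyridine, THF, 0 °C → rt
Reagents that add atoms: none
Why: Fluoride cleavage of the silyl ether under buffered, non-basic conditions frees C18–OH without acyl migration from O6, elimination of the tertiary alcohol or damage to the diene.

## Compound list

1 | methyl 3-oxocyclohex-1-ene-1-carboxylate | COC(=O)C1=CC(=O)CCC1 | starting material
2 | 3-[(4-methoxybenzyl)oxy]propanal | COc1ccc(COCCC=O)cc1 | starting material
3 | methyl (1R)-3-[diethoxy(methyl)silyl]oxycyclohex-2-ene-1-carboxylate | CCO[Si](C)(OCC)OC1=C[C@H](C(=O)OC)CCC1 | intermediate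
4 | methyl (1R,2R)-2-[(1S)-1-hydroxy-3-[(4-methoxybenzyl)oxy]propyl]-3-oxocyclohexane-1-carboxylate | COc1ccc(COCC[C@H](O)[C@@H]2C(=O)CCC[C@H]2C(=O)OC)cc1 | intermediate
5 | methyl (1R,2R)-2-[(1S)-3-[(4-methoxybenzyl)oxy]-1-(triethylsilyloxy)propyl]-3-oxocyclohexane-1-carboxylate | COc1ccc(COCC[C@H](O[Si](CC)(CC)CC)[C@@H]2C(=O)CCC[C@H]2C(=O)OC)cc1 | intermediate
6 | potassium enolate of 5 (C10–OK, C10=C1) | COc1ccc(COCC[C@H](O[Si](CC)(CC)CC)[C@@H]2C([O-])=CCC[C@H]2C(=O)OC)cc1.[K+] | intermediate
7 | methyl (1R,2R)-2-[(1S)-3-[(4-methoxybenzyl)oxy]-1-(triethylsilyloxy)propyl]-3-(trifluoromethylsulfonyloxy)cyclohex-3-ene-1-carboxylate | COc1ccc(COCC[C@H](O[Si](CC)(CC)CC)[C@@H]2C(OS(=O)(=O)C(F)(F)F)=CCC[C@H]2C(=O)OC)cc1 | intermediate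
8 | methyl (1R,2S)-2-[(1S)-3-[(4-methoxybenzyl)oxy]-1-(triethylsilyloxy)propyl]-3-methylcyclohex-3-ene-1-carboxylate | COc1ccc(COCC[C@H](O[Si](CC)(CC)CC)[C@@H]2C(C)=CCC[C@H]2C(=O)OC)cc1 | intermediate
9 | lithium ester enolate of 8 (C4=C18) | COc1ccc(COCC[C@H](O[Si](CC)(CC)CC)[C@@H]2C(C)=CCCC2=C([O-])OC)cc1.[Li+] | intermediate
10 | methyl (1S,2R)-2-[(1S)-3-[(4-methoxybenzyl)oxy]-1-(triethylsilyloxy)propyl]-1,3-dimethylcyclohex-3-ene-1-carboxylate | COc1ccc(COCC[C@H](O[Si](CC)(CC)CC)[C@@H]2C(C)=CCC[C@]2(C)C(=O)OC)cc1 | intermediate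
11 | [(1S,2R)-2-[(1S)-3-[(4-methoxybenzyl)oxy]-1-(triethylsilyloxy)propyl]-1,3-dimethylcyclohex-3-en-1-yl]methanol | COc1ccc(COCC[C@H](O[Si](CC)(CC)CC)[C@@H]2C(C)=CCC[C@]2(C)CO)cc1 | intermediate
12 | 18-O-triisopropylsilyl ether of 11, (4S,5R,6S) | COc1ccc(COCC[C@H](O[Si](CC)(CC)CC)[C@@H]2C(C)=CCC[C@]2(C)CO[Si](C(C)C)(C(C)C)C(C)C)cc1 | intermediate
13 | (3S)-3-[(1R,6S)-2,6-dimethyl-6-[(triisopropylsilyloxy)methyl]cyclohex-2-en-1-yl]-3-(triethylsilyloxy)propan-1-ol | OCC[C@H](O[Si](CC)(CC)CC)[C@@H]1C(C)=CCC[C@]1(C)CO[Si](C(C)C)(C(C)C)C(C)C | intermediate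
14 | (3S)-3-[(1R,6S)-2,6-dimethyl-6-[(triisopropylsilyloxy)methyl]cyclohex-2-en-1-yl]-3-(triethylsilyloxy)propanal | O=CC[C@H](O[Si](CC)(CC)CC)[C@@H]1C(C)=CCC[C@]1(C)CO[Si](C(C)C)(C(C)C)C(C)C | intermediate
15 | (3S)-3-[(1R,6S)-2,6-dimethyl-6-[(triisopropylsilyloxy)methyl]cyclohex-2-en-1-yl]-3-(triethylsilyloxy)propanoic acid | OC(=O)C[C@H](O[Si](CC)(CC)CC)[C@@H]1C(C)=CCC[C@]1(C)CO[Si](C(C)C)(C(C)C)C(C)C | intermediate
16 | isobutyl carbonic mixed anhydride of 15 | CC(C)COC(=O)OC(=O)C[C@H](O[Si](CC)(CC)CC)[C@@H]1C(C)=CCC[C@]1(C)CO[Si](C(C)C)(C(C)C)C(C)C | intermediate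
17 | (4S)-1-diazo-4-[(1R,6S)-2,6-dimethyl-6-[(triisopropylsilyloxy)methyl]cyclohex-2-en-1-yl]-4-(triethylsilyloxy)butan-2-one | [N-]=[N+]=CC(=O)C[C@H](O[Si](CC)(CC)CC)[C@@H]1C(C)=CCC[C@]1(C)CO[Si](C(C)C)(C(C)C)C(C)C | intermediate
18 | (1S,4S,5R,6S,9R,10R)-1,9-cyclo-4,10-dimethyl-6-(triethylsilyloxy)-4-[(triisopropylsilyloxy)methyl]decalin-8-one | O=C1C[C@H](O[Si](CC)(CC)CC)[C@@H]2[C@@]3(C)[C@@H](CC[C@]2(C)CO[Si](C(C)C)(C(C)C)C(C)C)[C@@H]13 | intermediate
19 | lithium C8/C9 enolate of the cis-decalin, (4S,5R,6S,10R) | [Li+].[O-]C1=C[C@]2(C)CCC[C@](C)(CO[Si](C(C)C)(C(C)C)C(C)C)[C@@H]2[C@@H](O[Si](CC)(CC)CC)C1 | intermediate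
20 | (4S,5R,6S,9S,10R)-9-allyl-4,10-dimethyl-6-(triethylsilyloxy)-4-[(triisopropylsilyloxy)methyl]decalin-8-one | C=CC[C@H]1[C@]2(C)CCC[C@](C)(CO[Si](C(C)C)(C(C)C)C(C)C)[C@@H]2[C@@H](O[Si](CC)(CC)CC)CC1=O | intermediate
21 | (4S,5R,6S,9R,10S)-9-allyl-4,10-dimethyl-8-methylidene-6-(triethylsilyloxy)-4-[(triisopropylsilyloxy)methyl]decalin | C=CC[C@H]1[C@]2(C)CCC[C@](C)(CO[Si](C(C)C)(C(C)C)C(C)C)[C@@H]2[C@@H](O[Si](CC)(CC)CC)CC1=C | intermediate
22 | (4S,5R,6S,9R,10S)-9-allyl-4,10-dimethyl-8-methylidene-4-[(triisopropylsilyloxy)methyl]decalin-6-ol | C=CC[C@H]1[C@]2(C)CCC[C@](C)(CO[Si](C(C)C)(C(C)C)C(C)C)[C@@H]2[C@@H](O)CC1=C | intermediate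
23 | (4S,5R,9R,10S)-9-allyl-4,10-dimethyl-8-methylidene-4-[(triisopropylsilyloxy)methyl]decalin-6-one | C=CC[C@H]1[C@]2(C)CCC[C@](C)(CO[Si](C(C)C)(C(C)C)C(C)C)[C@@H]2C(=O)CC1=C | intermediate
24 | (4S,5S,9R,10S)-9-allyl-4,8,10-trimethyl-4-[(triisopropylsilyloxy)methyl]-Δ7-octalin-6-one | C=CC[C@H]1[C@]2(C)CCC[C@](C)(CO[Si](C(C)C)(C(C)C)C(C)C)[C@H]2C(=O)C=C1C | intermediate
25 | (4S,5S,7R,8R,9S,10S)-9-allyl-7,8-epoxy-4,8,10-trimethyl-4-[(triisopropylsilyloxy)methyl]decalin-6-one | C=CC[C@H]1[C@]2(C)CCC[C@](C)(CO[Si](C(C)C)(C(C)C)C(C)C)[C@H]2C(=O)[C@H]3[C@]1(C)O3 | intermediate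
26 | (4S,5S,8S,9S,10S)-9-allyl-8-hydroxy-4,8,10-trimethyl-4-[(triisopropylsilyloxy)methyl]decalin-6-one | C=CC[C@H]1[C@]2(C)CCC[C@](C)(CO[Si](C(C)C)(C(C)C)C(C)C)[C@H]2C(=O)C[C@]1(C)O | intermediate
27 | (4S,5S,6R,8S,9S,10R)-9-allyl-4,8,10-trimethyl-4-[(triisopropylsilyloxy)methyl]decalin-6,8-diol | C=CC[C@H]1[C@]2(C)CCC[C@](C)(CO[Si](C(C)C)(C(C)C)C(C)C)[C@H]2[C@H](O)C[C@]1(C)O | intermediate
28 | B-(C13)-alkyl-9-borabicyclo[3.3.1]nonane adduct of 27 (hydroxyls drawn free) | C(CC[C@H]3[C@]4(C)CCC[C@](C)(CO[Si](C(C)C)(C(C)C)C(C)C)[C@H]4[C@H](O)C[C@]3(C)O)B1C2CCCC1CCC2 | intermediate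
29 | (4S,5S,6R,8S,9S,10R)-9-(3-hydroxypropyl)-4,8,10-trimethyl-4-[(triisopropylsilyloxy)methyl]decalin-6,8-diol | OCCC[C@H]1[C@]2(C)CCC[C@](C)(CO[Si](C(C)C)(C(C)C)C(C)C)[C@H]2[C@H](O)C[C@]1(C)O | intermediate
30 | 8,13-lactol (13-hydroxy-8,13-epoxide) of the 6-ol, (4S,5S,6R,8S,9S,10R), anomers | OC1CC[C@H]2[C@]3(C)CCC[C@](C)(CO[Si](C(C)C)(C(C)C)C(C)C)[C@H]3[C@H](O)C[C@]2(C)O1 | intermediate
31 | (4S,5S,6R,8S,9S,10R)-9-(but-3-ynyl)-4,8,10-trimethyl-4-[(triisopropylsilyloxy)methyl]decalin-6,8-diol | C#CCC[C@H]1[C@]2(C)CCC[C@](C)(CO[Si](C(C)C)(C(C)C)C(C)C)[C@H]2[C@H](O)C[C@]1(C)O | intermediate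
32 | 6-acetate of 31 | C#CCC[C@H]1[C@]2(C)CCC[C@](C)(CO[Si](C(C)C)(C(C)C)C(C)C)[C@H]2[C@H](OC(C)=O)C[C@]1(C)O | intermediate
33 | 18-O-triisopropylsilyl ether of 34 | C=CC(=C)CC[C@H]1[C@]2(C)CCC[C@](C)(CO[Si](C(C)C)(C(C)C)C(C)C)[C@H]2[C@H](OC(C)=O)C[C@]1(C)O | intermediate
34 | (4S,5S,6R,8S,9S,10R)-6-acetoxylabda-13(16),14-diene-8,18-diol (CNP0312185.1) | C=CC(=C)CC[C@H]1[C@]2(C)CCC[C@](C)(CO)[C@H]2[C@H](OC(C)=O)C[C@]1(C)O | target

## Step count and risks

Total step count: 24. Longest linear sequence: 24 steps (from 1; aldehyde 2 enters in step 1).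

Least certain steps:

**Step 11 (key step).** The most likely failure is diversion of the carbenoid into 1,5-insertion at the activated allylic C5–H bond, or capture by the C6 oxygen; both are five-membered processes, whereas cyclopropanation closes a six-membered ring. Fallback, setting out from acid 15: homologation with 1,1'-carbonyldiimidazole and Mg(O2CCH2CO2CH2CH=CH2)2 gives allyl β-keto ester F1. Diazo transfer (4-acetamidobenzenesulfonyl azide, Et3N) gives allyl α-diazo-β-keto ester F2. Cu(acac)2 in refluxing toluene then gives cyclopropyl β-keto ester F3, since copper carbenoids of this class add to alkenes rather than insert into C–H bonds. SmI2 cuts C1–C9 to give β-keto allyl ester F4, and Pd(PPh3)4 (zerovalent palladium) effects decarboxylative allylation at C9 on the convex face. The fallback rejoins the route at 20.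

**Step 5.** Face selectivity in the methylation may be eroded if the enolate reacts through a conformer with the C5 chain pseudoequatorial. Fallback, setting out from 8: HF·pyridine and a trace of acid remove the silyl group and close the trans-fused 18,6-lactone F5. Methylation of its enolate (LiN(iPr)2, MeI) at the ring-fusion carbon gives the cis-fused methylated lactone F6, the five-membered ring forcing C18 and C6 onto one face. LiAlH4 gives 6,18-diol F7, iPr3SiOTf silylates the primary hydroxyl to give 18-silyl ether F8, and Et3SiOTf then returns to the route at 12.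

**Step 12.** Proton exchange between enolate 19 and product 20 in ammonia may cause loss of regiocontrol and dialkylation, or O-allylation may compete, because the enolate carbon is neopentyl. Fallback, setting out from 18: after the same Li/NH3 cleavage, enolate 19 is quenched with allyl chloroformate to give allyl enol carbonate F9. Pd(PPh3)4 then brings about decarboxylative Tsuji allylation, regiospecific at C9 and on the convex face, returning to the route at 20.

**Step 18.** The β-alkoxy ketone stage may suffer retro-aldol cleavage or β-elimination before it is reduced, since the alkoxide and ketone coexist briefly after protonation. Fallback, setting out from 25: SmI2 in THF/MeOH at –78 °C opens the epoxide and 26 is isolated. Et3SiOTf masks the tertiary hydroxyl to give 8-O-triethylsilyl hydroxy ketone F10. Li/NH3 with MeOH gives the equatorial 6-ol as 8-O-triethylsilyl 6-ol F11, and PPTS/MeOH returns to the route at 27.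

**Step 20.** The oxoammonium salt may over-oxidise the lactol to the lactone, as it also oxidises hemiacetals. Fallback, setting out from 29: excess PhI(OAc)2 with TEMPO drives the oxidation fully to 13,8-lactone F12, and i-Bu2AlH at –78 °C reduces it to the lactol, returning to the route at 30.

## Further compounds

F1 | step 11 | allyl β-keto ester (C8 ketone, C9 methylene bearing CO2allyl), (4S,5R,6S) | C=CCOC(=O)CC(=O)C[C@H](O[Si](CC)(CC)CC)[C@@H]1C(C)=CCC[C@]1(C)CO[Si](C(C)C)(C(C)C)C(C)C
F2 | step 11 | allyl α-diazo-β-keto ester, (4S,5R,6S) | C=CCOC(=O)C(=[N+]=[N-])C(=O)C[C@H](O[Si](CC)(CC)CC)[C@@H]1C(C)=CCC[C@]1(C)CO[Si](C(C)C)(C(C)C)C(C)C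
F3 | step 11 | cyclopropyl β-keto ester (9-allyloxycarbonyl analogue of 18) | O=C1C[C@H](O[Si](CC)(CC)CC)[C@@H]2[C@@]3(C)[C@@H](CC[C@]2(C)CO[Si](C(C)C)(C(C)C)C(C)C)[C@@]13C(=O)OCC=C
F4 | step 11 | β-keto allyl ester of the cis-decalin (9-allyloxycarbonyl-8-ketone, C9 not defined) | C=CCOC(=O)C1[C@]2(C)CCC[C@](C)(CO[Si](C(C)C)(C(C)C)C(C)C)[C@@H]2[C@@H](O[Si](CC)(CC)CC)CC1=O
F5 | step 5 | trans-fused 18,6-lactone | O=C1O[C@@H](CCOCc2ccc(OC)cc2)[C@@H]3C(C)=CCC[C@@H]13
F6 | step 5 | cis-fused 4-methyl 18,6-lactone | O=C1O[C@@H](CCOCc2ccc(OC)cc2)[C@@H]3C(C)=CCC[C@]13C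
F7 | step 5 | 6,18-diol, (4S,5R,6S) | COc1ccc(COCC[C@H](O)[C@@H]2C(C)=CCC[C@]2(C)CO)cc1
F8 | step 5 | 18-O-triisopropylsilyl 6-ol, (4S,5R,6S) | COc1ccc(COCC[C@H](O)[C@@H]2C(C)=CCC[C@]2(C)CO[Si](C(C)C)(C(C)C)C(C)C)cc1
F9 | step 12 | allyl enol carbonate of enolate 19 | C=CCOC(=O)OC1=C[C@]2(C)CCC[C@](C)(CO[Si](C(C)C)(C(C)C)C(C)C)[C@@H]2[C@@H](O[Si](CC)(CC)CC)C1
F10 | step 18 | 8-O-triethylsilyl ether of 26 | C=CC[C@H]1[C@]2(C)CCC[C@](C)(CO[Si](C(C)C)(C(C)C)C(C)C)[C@H]2C(=O)C[C@]1(C)O[Si](CC)(CC)CC
F11 | step 18 | 8-O-triethylsilyl ether of 27 | C=CC[C@H]1[C@]2(C)CCC[C@](C)(CO[Si](C(C)C)(C(C)C)C(C)C)[C@H]2[C@H](O)C[C@]1(C)O[Si](CC)(CC)CC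
F12 | step 20 | 13,8-lactone of the 6-ol | O=C1CC[C@H]2[C@]3(C)CCC[C@](C)(CO[Si](C(C)C)(C(C)C)C(C)C)[C@H]3[C@H](O)C[C@]2(C)O1
A1 | alternative 1 | 6-O-diethylsilyl-8-O-trimethylsilyl gem-dimethyl decalin with 13-ketone ethylene ketal | CC1(CC[C@H]2[C@]3(C)CCCC(C)(C)[C@H]3[C@H](O[SiH](CC)CC)C[C@]2(C)O[Si](C)(C)C)OCCO1
A2 | alternative 1 | 6,18-bridged oxasilinane | CC1(CC[C@H]2[C@]3(C)CCC[C@]4(C)C[Si](CC)(CC)O[C@H](C[C@]2(C)O[Si](C)(C)C)[C@@H]34)OCCO1
A3 | alternative 2 | (2E,7R)-8-(tert-butyldimethylsilyloxy)-3,7-dimethyl-7-(5-methylfuran-2-yl)oct-2-enal | O=C/C=C(\C)CCC[C@](C)(CO[Si](C)(C)C(C)(C)C)c1ccc(C)o1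
A4 | alternative 2 | 5,8-epoxy-bridged octalin C11 aldehyde | O=C[C@H]1[C@]2(C)CCC[C@](C)(CO[Si](C)(C)C(C)(C)C)[C@@]23C=C[C@]1(C)O3
A5 | alternative 3 | 2,6-dimethyl-1,4-benzoquinone | CC1=CC(=O)C=C(C)C1=O
A6 | alternative 3 | (E)-tert-butyldimethyl[(2-methylpenta-2,4-dien-1-yl)oxy]silane | C=C/C=C(\C)CO[Si](C)(C)C(C)(C)C
A7 | alternative 3 | cis-fused ene-dione adduct | O=C1[C@]2(C)CC=C[C@](C)(CO[Si](C)(C)C(C)(C)C)[C@@H]2C(=O)C=C1C
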